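All runs stem from a simulated flask with constants of no real substance; scatter was added.

Two things are asked of this row of flasks: how much product Ux.Wy stands in each at the end, and what course those numbers take as the charge of Vo goes up. Qo is the substrate and Ux the reagent.

the same everywhere: Ux 0.125 M
- Tuesday's: Qo 0.17 M; Vo 5 mM; run made earlier
- south-east: Qo 0.25 M; Vo 5.00 mM; time 25 min
- east: Qo 0.25 M; Vo 10.0 mM; time 25 min
- north: Qo 0.25 M; Vo 20.0 mM; time 25 min
- south-west: Qo 0.25 M; Vo 40.0 mM; time 25 min
- north-west: Qo 0.25 M; Vo 80.0 mM; time 25 min

- Tuesday's (time / min: Ux.Wy / %, Qo / %): 1.33: 8.4, 20.5; 4.00: 10.5, 8.4; 8.00: 11.7, 6.1; 10.0: 11.5, 5.1; 15.0: 10.5, 4.0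

(scatter of a reading: 0.5 percentage points)

- the earlier runs were read with a standard deviation of 0.5 percentage points
- "hardly changes" means that all values lie within two and a half points (for a concentration: within two and a half percent of the largest)
- no earlier run changes the charge of Vo; that part of a forecast is a guess

1. amount of Ux.Wy at the end, in percent of the Qo charged for south-east, east, north, south-west, north-west, in this order
2. the course of these numbers from the first flask to the last (hardly changes / rises all the way / falls all the way / rises, then falls / falls, then rises)

In Tuesday's run Ux.Wy reads 10.5% at 4.00 min and 10.5% at 15.0 min, while Qo still falls from 8.4% to 4.0%. Qo goes on reacting, then, while the product readings of that stretch lie within 1.2 percentage points of each other, against a scatter of 0.5 points, so any growth of the product there is slow next to the fall of Qo. Ux is not read, but it is charged below Qo, so we take this slow stretch as a sign that Ux is the limiting reagent.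

The bench rule that follows is to count product against the reagent, not the substrate. We call this the reagent yield, the part of the Ux charge that ends as Ux.Wy. The mean of Tuesday's readings from 4.00 min on gives 15.0%. In the new flasks the Ux charge is 50.0% of the Qo charge, so our reckoning gives 7.51% of the Qo charged in every flask, a row that hardly changes.

The border of this rule is the ratio c(Vo)/c(Ux). It is 4.00% on Tuesday and in south-east, but 64.0% in north-west, so that is the flask where we trust the rule least.

The forecast differs from our reckoning. It gives 6.5%, 10%, 14%, 16% and 15%, with the course "rises, then falls", and it says: “If Vo promotes product formation, yield rises with Vo, with diminishing returns.”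

The flasks give 6.80%, 6.88%, 7.04%, 7.37% and 8.04%, and the course is "hardly changes".

    Qo ⇌ Wy (K = 0.390, k = 0.00770 s⁻¹)
    Qo + Ux → Qo.Ux (k = 0.220 L mol⁻¹ s⁻¹)
    Ux + Wy → Ux.Wy (k = 0.260 L mol⁻¹ s⁻¹)
    2 Qo → Jy (k = 0.0220 L mol⁻¹ s⁻¹)
    Wy → Ul (k = 0.00160 s⁻¹)
    Qo + Vo → Qo.Vo (k = 0.470 L mol⁻¹ s⁻¹)

Counted against Ux, south-east gives a reagent yield of 13.6% and north-west 16.1%, on either side of the 15.0% read from Tuesday. At the end, Ux left is 0% of its charge in south-east and 0.67% in north-west. In south-east the wearing away of Ux is the largest single effect on the product: with Ux held at its charge, that flask reaches 12.2% instead of 6.80%.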